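(The earlier runs and the new flask were computed with constants of no real substance; scatter was added.)

The elm run ended at 30.0 h with G at 52.8% and X at 27.9% of the L charged, and the question was what these two become over the 12 d of Sunday's and Thursday's flasks.

| flask | L | temperature | remark | time |
|---|---|---|---|---|
| elm | 20 mM | 90 °C | run made earlier |  |
| Thursday's | 10 mM | 115 °C |  | 12 d |
| Sunday's | 10 mM | 90 °C |  | 12 d |

elm run (percent of the L charged)

| time / h | L / % | E / % | G / % | Q / % | X / % | D / % |
|---|---|---|---|---|---|---|
| 2.00 | 76.9 | 0.8 | 24.2 | 0 | 3.8 | 0.5 |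
| 6.00 | 43.5 | 0 | 50.1 | 4.1 | 6.4 | 0.4 |
| 10.0 | 24.1 | 0 | 58.7 | 4.4 | 13.3 | 0.9 |
| 15.0 | 13.2 | 0.5 | 61.5 | 8.3 | 19.3 | 0.2 |
| 20.0 | 6.6 | 1.3 | 59.9 | 11.1 | 22.1 | 0 |
| 30.0 | 0.9 | 1.5 | 52.8 | 15.8 | 27.9 | 2.5 |

(scatter of a reading: 1 percentage point)

- the numbers in the tables scatter with a standard deviation of 1 percentage point
- the earlier runs do not show what temperature does; that part of a forecast is a guess

- which of these there is most of at the end, counted by the L in it, Thursday's (X / Q / E / G / D)
- which of these there is most of at the end, counted by the L in it, Sunday's (X / Q / E / G / D)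
- amount of the one of these that there is most of at the end, in percent of the L charged, Thursday's
- amount of the one of these that there is most of at the end, in percent of the L charged, Sunday's

I followed one molecule and supposed that it wanders among L, G and X, my pool, until it leaves for Q, D or E. In the elm run the pool fell from 94.0% at 15.0 h to 81.6% at 30.0 h, so I read 0.00943 h⁻¹ as k, the drain constant, the fraction of the pool leaving per hour. Of what had left by that last reading, Q held 79.8%, a reading of the selectivity at the exit.

I assumed that the smaller charge changes neither number. Sunday's flask, at the elm temperature, then keeps 7.16% in the pool, and Q comes to 74.1%, the most. For Thursday's flask at 115 °C I could only guess: with the same selectivity and a pool drained to the end, Q stands near 79.8%.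

The forecast differed from this. For Thursday's flask it gave X at 55%, and for Sunday's flask X at 57%, on the ground that “G ends up in X and Q”, whereas I kept X in the pool.

Thursday's flask gave Q at 83.1%, and Sunday's flask gave Q at 74.4%.

    X → D (k = 0.00500 h⁻¹, Ea = 122 kJ mol⁻¹)
    G ⇌ X (K = 0.550, k = 0.0420 h⁻¹, Ea = 120 kJ mol⁻¹, ΔH = −6.00 kJ mol⁻¹)
    D ⇌ E (K = 14.0, k = 0.0280 h⁻¹, Ea = 129 kJ mol⁻¹, ΔH = −4.00 kJ mol⁻¹)
    G → Q (k = 0.0110 h⁻¹, Ea = 123 kJ mol⁻¹)
    L → G (k = 0.140 h⁻¹, Ea = 105 kJ mol⁻¹)
    (constants at 90 °C)

In Sunday's flask L, G and X together held 8.30% at 12.0 d, against the 7.16% reckoned with k. At that time in Sunday's flask, the forward rate alone of G turning into X gave G a half-life of 0.69 d, while the slowest mode of the whole flask had a half-life of 3.28 d, and k had given 3.06 d. On the neighbour, Sunday's flask stopped at 5.0 d, k leaves 34.9% in the pool and puts Q at 51.9%. That flask held 36.4% in L, G and X, and Q at 52.2%.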